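**Assumption:** Lupalbigenin (6,3'-diprenylgenistein, C25H26O5) has no stereocentres, and both alkenes end in a gem-dimethyl group, so there is no E/Z issue. The "single enantiomer" requirement therefore does not apply, and no step needs stereocontrol.

## Retrosynthetic overview
1. Both prenyl groups come from allyl groups by a double cross-metathesis with 2-methyl-2-butene, run last on the free triphenol so that no acid ever meets an o-prenylphenol.
2. The C6 and C3' allyl groups come from one double aromatic Claisen rearrangement of a 5,4'-di-O-allyl ether. C6 is the only free ortho position to O-5, and C3' and C5' are equivalent.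
3. The 7-OH is masked as a MOM ether first, using its much higher acidity, so that only O-5 and O-4' carry allyl groups.
4. No ring is formed. Rings A, C and B are all bought intact as genistein.

## Route

**Step 1**
Reactants: 1 genistein (5,7,4'-trihydroxyisoflavone); 2 chloromethyl methyl ether
Product: 3, 7-O-MOM-genistein [5-hydroxy-3-(4-hydroxyphenyl)-7-(methoxymethoxy)-4H-chromen-4-one]
Conditions: t-BuOK (1.0 equiv), DMF, 0 °C, 15 min; then MOMCl (1.0 equiv), 0 °C → rt, 2 h
Reagents that add atoms: MOMCl, COCCl
Why: This is a chemoselective Williamson-type O-alkylation, because one equivalent of base deprotonates only the 7-OH (a vinylogous acid, pKa ≈ 7, versus ≈ 10 for 4'-OH and a chelated 5-OH), so the mono-anion reacts at O-7; no stereocentre is formed.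

**Step 2**
Reactants: 3, 7-O-MOM-genistein; 4 allyl bromide
Product: 5, 5-(allyloxy)-3-[4-(allyloxy)phenyl]-7-(methoxymethoxy)-4H-chromen-4-one
Conditions: allyl bromide (4 equiv), K2CO3 (5 equiv), cat. TBAI, DMF, 60 °C, 12 h
Reagents that add atoms: allyl bromide, C=CCBr (two equivalents incorporated)
Why: This is an exhaustive Williamson etherification in which excess reagent and warm DMF overcome the hydrogen-bonded 5-OH, while the MOM ether and the chromone are stable to anhydrous carbonate.

**Step 3**
Reactants: 5, the 5,4'-di-O-allyl-7-O-MOM isoflavone
Product: 6, 6-allyl-3-(3-allyl-4-hydroxyphenyl)-5-hydroxy-7-(methoxymethoxy)-4H-chromen-4-one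
Conditions: PhNEt2, 210 °C (sealed tube or µW, Ar), 1–2 h
Reagents that add atoms: none
Why: This is a double aromatic [3,3] Claisen rearrangement in which the O-5 allyl can only migrate to C6 (C4a is blocked, and the unhindered dienone tautomerises before any Cope shift to C8) and the O-4' allyl goes to the equivalent C3'/C5', with the new 5-OH···O=C4 chelate adding driving force. The amine solvent buffers the MOM group, and any adventitious MOM loss is harmless because Step 4 removes it.

**Step 4**
Reactants: 6, the 6,3'-diallyl-7-O-MOM isoflavone
Product: 7, 6,3'-diallylgenistein [6-allyl-3-(3-allyl-4-hydroxyphenyl)-5,7-dihydroxy-4H-chromen-4-one]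
Conditions: 3 M aq HCl, MeOH–THF, 55 °C, 2 h
Reagents that add atoms: none
Why: This is an acid-catalysed acetal (MOM) hydrolysis, and terminal allyl groups do not protonate under dilute acid, unlike prenyl groups, so no chroman or dihydrofuran forms and the isoflavone core is acid-stable.

**Step 5**
Reactants: 7, 6,3'-diallylgenistein; 8, 2-methyl-2-butene
Product: 9, lupalbigenin (target)
Conditions: Grubbs II (10 mol %), 1,4-benzoquinone (10 mol %), 2-methyl-2-butene/CH2Cl2 (about 1:1, large excess), 40 °C, sealed tube, 14 h
Reagents that add atoms: 2-methyl-2-butene, CC=C(C)C (delivers =C(CH3)2 twice; propene is lost)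
Why: This is a double olefin cross-metathesis of type-I terminal allyl arenes with excess trisubstituted alkene, which gives the trisubstituted prenyl termini essentially irreversibly. Free phenols and the electron-poor chromone C2=C3 bond are inert to the Ru carbene, benzoquinone suppresses allyl → propenyl isomerisation, and no stereoelement is created.

## Compound list
| No. | Name | SMILES | Role |
|---|---|---|---|
| 1 | Genistein | O=c1c(-c2ccc(O)cc2)coc2cc(O)cc(O)c12 | starting material |
| 2 | Chloromethyl methyl ether | COCCl | starting material |
| 3 | 7-O-MOM-genistein | O=c1c(-c2ccc(O)cc2)coc2cc(OCOC)cc(O)c12 | intermediate |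
| 4 | Allyl bromide | C=CCBr | starting material |
| 5 | 5,4'-Di-O-allyl-7-O-MOM-genistein | O=c1c(-c2ccc(OCC=C)cc2)coc2cc(OCOC)cc(OCC=C)c12 | intermediate |
| 6 | 6,3'-Diallyl-7-O-MOM-genistein | O=c1c(-c2ccc(O)c(CC=C)c2)coc2cc(OCOC)c(CC=C)c(O)c12 | intermediate |
| 7 | 6,3'-Diallylgenistein | O=c1c(-c2ccc(O)c(CC=C)c2)coc2cc(O)c(CC=C)c(O)c12 | intermediate |
| 8 | 2-Methyl-2-butene | CC=C(C)C | starting material |
| 9 | Lupalbigenin | CC(C)=CCc1cc(-c2coc3cc(O)c(CC=C(C)C)c(O)c3c2=O)ccc1O | target |

## Summary
**Total steps:** 5. **Longest linear sequence:** 5.

**Steps most likely to fail, each with a fallback**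
1. **Step 3, double Claisen.** The risks are partial para-migration to C8, dihydrobenzofuran formation and incomplete B-ring rearrangement. Fallback: drop the sigmatropic approach. Di-iodinate 3 at C6 and C3' with BnMe3N·ICl2/CaCO3 (ortho to the 5-OH and 4'-OH), install both prenyl groups directly by a double Pd-catalysed Stille coupling with tributyl(3-methylbut-2-enyl)stannane, then remove the MOM group.
2. **Step 1, mono-7-O-protection.** The risk is contamination with 4'-O-MOM and 7,4'-bis-MOM products. Fallback: protect everything and unmask one position. Peracetylate genistein, cleave the 7-acetate selectively (PhSH/imidazole, NMP), put MOM on the only free OH, then methanolyse the 5- and 4'-acetates (K2CO3/MeOH) to reach 3 unambiguously.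
3. **Step 5, double cross-metathesis on the free triphenol.** The risks are isomerisation to propenyl arenes, mono-conversion and poor solubility. Fallback: replace metathesis with carbonyl olefination. Cap the 5- and 4'-OH of 6 as MOM ethers, cleave both allyl groups to arylacetaldehydes (OsO4/NaIO4, Lemieux–Johnson), carry out a double Wittig reaction with Ph3P=C(CH3)2, then remove the MOM groups with mild acid.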